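**What remained.** Tuesday's run still held 68.5% of its starting material at 10.0 min, and I reckoned from how that leftover had shrunk. Reagent was charged nearly equal to starting material in Tuesday's flask, so I took the two to fall together, and I assumed a rate first order in starting material, reagent and free catalyst. The reciprocal of the fraction left should then climb steadily, and between 4.00 min and 10.0 min, past the quicker start, I read a climb of 0.0381 min⁻¹.

| flask | starting material | reagent | free catalyst | added ligand | temperature | remark | time |
|---|---|---|---|---|---|---|---|
| Tuesday's | 0.20 M | 1.05 equiv | 1.6 mol% | 8.7 mM | 20 °C | run made earlier |  |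
| violet | 0.18 M | 1.60 equiv | 1.6 mol% | 6.0 mM | 20 °C |  | 15 min |
| grey | 0.18 M | 1.05 equiv | 1.6 mol% | 8.7 mM | 20 °C |  | 15 min |
| ochre | 0.18 M | 1.05 equiv | 0.4 mol% | 8.7 mM | 20 °C |  | 15 min |
| teal | 0.50 M | 1.05 equiv | 0.4 mol% | 8.7 mM | 20 °C |  | 15 min |
| amber | 0.50 M | 2.10 equiv | 1.6 mol% | 6.0 mM | 20 °C |  | 15 min |
| red | 0.060 M | 0.350 equiv | 1.6 mol% | 8.7 mM | 50 °C |  | 15 min |

Tuesday's run (percent of the starting material charged)

| time / min | target / % | starting material / % |
|---|---|---|
| 1.33 | 8.3 | 92.5 |
| 2.50 | 12.1 | 87.0 |
| 4.00 | 16.7 | 81.2 |
| 5.00 | 21.1 | 79.9 |
| 6.00 | 22.0 | 76.4 |
| 8.00 | 27.5 | 73.3 |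
| 10.0 | 31.9 | 68.5 |

(each reading ± 0.5 percentage points)

- the analysis behind the earlier runs scatters by 0.5 percentage points, standard deviation
- the earlier runs do not show what temperature does; that part of a forecast is a guess
- no earlier run changes the charge of free catalyst; that part of a forecast is a guess
- no earlier run changes the charge of added ligand; that part of a forecast is a guess

- the flasks put in order of amount of target, in percent of the starting material charged, best first, at 15 min (violet / grey / ochre / teal / amber / red)
- the amount of target, in percent of the starting material charged of the flask you put first, at 15 min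
- the amount of target, in percent of the starting material charged of the flask you put last, at 15 min

**One number.** I defined N as the pseudo-first-order lifetimes of starting material that a flask gets in its time, with catalyst and reagent taken at their charged concentrations; for Tuesday's flask over 15 min that is 0.571. Loadings and equivalents are counted on the starting material, and in this reckoning N goes with the square of its concentration, with the catalyst loading and with the reagent equivalents. That gave amber 7.14, teal 0.892, violet 0.705, grey 0.462 and ochre 0.116. With near-equal charges, I took target as N divided by one plus N, so I reckoned ochre at 10.4%, while amber should convert nearly all of its starting material.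

**Was it enough?** No, in two places. Violet's N is lower than teal's, but violet carries 6.0 mM of added ligand against teal's 8.7 mM, and no earlier run changes that charge, so I left that pair open. Red at 20 °C would have 0.0171, so at 50 °C heat must multiply it by 6.78 to match ochre, a guess. I committed to amber first and a last place near ochre's figure.

**The forecast.** It gave amber > violet > teal > grey > red > ochre, with 97% and 10%, and added: “Red against ochre is nearly a tie”.

**The result.** The flasks gave amber > violet > teal > grey > ochre > red; amber reached 97.5% on its N of 7.14, and red's 8.53% stood below ochre's 11.3%.

    starting material + reagent + free catalyst → target + free catalyst, rate k1*[starting material]*[reagent]*[free catalyst]/(1 + ([starting material]/sat1)) (0.450 M, k = 2.60 L² mol⁻² s⁻¹, Ea = 45.0 kJ mol⁻¹)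
    free catalyst + target → spent catalyst (k = 0.00470 L mol⁻¹ s⁻¹, Ea = 59.0 kJ mol⁻¹)
    free catalyst + added ligand ⇌ idle complex (K = 120 L mol⁻¹, k = 0.570 L mol⁻¹ s⁻¹, Ea = 40.0 kJ mol⁻¹, ΔH = 7.00 kJ mol⁻¹)
    (constants at 20 °C)

**Less reagent.** Amber's neighbour, the same flask with 0.530 equiv of reagent, has N = 1.80, more than one lifetime, so I reckoned it close to the ceiling of its limiting reagent, target at that fraction of the starting material charged. It gave 45.8% of target, with 12% of its reagent left at 15.0 min.

All runs were generated by integration for substances that don't exist; scatter was added.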